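**Retrosynthetic overview**
- The last step frees the conjugated acid from a 2-(trimethylsilyl)ethyl ester with fluoride; acid is avoided because the target's para-alkoxybenzyl ester is acid-labile.
- Key disconnection: the C2–C3 bond of the succinate (alkenyl carbon to CH(CH3)). It is made by a nickel-catalysed enantioconvergent reductive coupling of a racemic α-chloropropanoate of the benzofuranylmethanol with an (E)-α-iodoenoate, which sets 3R and carries the alkene geometry over.
- Iodoenoate half: hept-1-yne, carboxylation, silylethyl ester, palladium-catalysed syn-hydrostannation, iododestannylation.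
- Alcohol half: 4-bromophenol, ortho-iodination, palladium-catalysed asymmetric heteroannulation with isoprene (sets 2S), Br to CHO to CH2OH, chloropropanoate.
- Rings: the benzene ring comes from 4-bromophenol; the dihydrofuran ring is the only ring formed (step 2).

Assumption: the SMILES is read literally (2S at the dihydrobenzofuran, 3R at the methyl-bearing carbon, Z hexylidene with the pentyl chain cis to CO2H); for the two chiral ligands (steps 2 and 10) the antipode that gives this sense is fixed in a model run.

**Step 1**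
Reactants: 1 4-bromophenol
Product: 2 4-bromo-2-iodophenol
Conditions: NIS (1.05 equiv), TsOH·H2O (10 mol%), MeCN, 0 °C to rt
Reagents that add atoms: N-iodosuccinimide, O=C1CCC(=O)N1I
Why: Electrophilic aromatic iodination directed by the hydroxyl group; the para position is blocked by bromine, so one equivalent gives the ortho-monoiodide.

**Step 2**
Reactants: 2 4-bromo-2-iodophenol; 3 isoprene (2-methylbuta-1,3-diene)
Product: 4 (2S)-5-bromo-2-(prop-1-en-2-yl)-2,3-dihydro-1-benzofuran
Conditions: Pd2(dba)3 (2.5 mol%), chiral sulfinamide monophosphine ligand of the TY-Phos type (10 mol%), NaOPh (2 equiv), isoprene (4 equiv), toluene, 40 °C, sealed tube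
Reagents that add atoms: none
Why: Asymmetric Heck/Tsuji–Trost heteroannulation (Larock-type diene annulation): zerovalent palladium inserts into C–I much faster than into C–Br, the aryl group adds to the unsubstituted terminus of isoprene, and the phenoxide closes the five-membered ring at the internal carbon of the π-allyl intermediate under ligand control, which sets 2S and leaves the isopropenyl group.

**Step 3**
Reactants: 4 (2S)-5-bromo-2-(prop-1-en-2-yl)-2,3-dihydro-1-benzofuran
Product: 7 (2S)-2-(prop-1-en-2-yl)-2,3-dihydro-1-benzofuran-5-carbaldehyde, via aryllithium 5 (not isolated), via lithium hemiaminalate 6 (not isolated)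
Conditions: n-BuLi (1.1 equiv), THF, −78 °C, 20 min; DMF (2 equiv), −78 to 0 °C; H2O quench
Reagents that add atoms: N,N-dimethylformamide, CN(C)C=O
Why: Bromine–lithium exchange followed by Bouveault-type formylation; at −78 °C exchange outruns deprotonation next to the allylic ether, so the 2S centre is untouched.

**Step 4**
Reactants: 7 (2S)-2-(prop-1-en-2-yl)-2,3-dihydro-1-benzofuran-5-carbaldehyde
Product: 8 [(2S)-2-(prop-1-en-2-yl)-2,3-dihydro-1-benzofuran-5-yl]methanol
Conditions: NaBH4 (0.5 equiv), MeOH, 0 °C
Reagents that add atoms: none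
Why: Chemoselective borohydride reduction of the aldehyde; the alkene and the aryl ether are inert.

**Step 5**
Reactants: 8 [(2S)-2-(prop-1-en-2-yl)-2,3-dihydro-1-benzofuran-5-yl]methanol; 9 2-chloropropanoyl chloride (racemic)
Product: 10 [(2S)-2-(prop-1-en-2-yl)-2,3-dihydro-1-benzofuran-5-yl]methyl (2RS)-2-chloropropanoate (1:1 epimers at the chlorine-bearing carbon)
Conditions: pyridine (1.5 equiv), CH2Cl2, 0 °C
Reagents that add atoms: none
Why: Acylation of the primary benzylic alcohol by an acid chloride, with pyridine scavenging HCl to protect the acid-sensitive isopropenyl ether; the C–Cl centre is left racemic because step 10 is stereoconvergent.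

**Step 6**
Reactants: 11 hept-1-yne
Product: 14 oct-2-ynoic acid, via lithium heptynide 12 (not isolated), via lithium oct-2-ynoate 13 (not isolated)
Conditions: n-BuLi (1.05 equiv), THF, −78 °C; CO2 (g), −78 °C to rt; 1 M HCl
Reagents that add atoms: carbon dioxide, O=C=O
Why: Deprotonation of the terminal alkyne and carboxylation of the lithium acetylide.

**Step 7**
Reactants: 14 oct-2-ynoic acid
Product: 16 2-(trimethylsilyl)ethyl oct-2-ynoate, via O-acylisourea 15 (not isolated)
Conditions: 2-(trimethylsilyl)ethanol (1.1 equiv), DCC (1.1 equiv), DMAP (5 mol%), CH2Cl2, 0 °C to rt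
Reagents that add atoms: 2-(trimethylsilyl)ethanol, C[Si](C)(C)CCO
Why: Steglich esterification; the silylethyl ester tolerates tin hydride, iodine and low-valent nickel and is later removed by fluoride without acid.

**Step 8**
Reactants: 16 2-(trimethylsilyl)ethyl oct-2-ynoate
Product: 17 2-(trimethylsilyl)ethyl (2E)-2-(tributylstannyl)oct-2-enoate
Conditions: Bu3SnH (1.1 equiv, slow addition), Pd(PPh3)4 (2 mol%), THF, 0 °C to rt
Reagents that add atoms: tributyltin hydride, CCCC[SnH](CCCC)CCCC
Why: Palladium-catalysed syn-hydrostannation of an alkynoate puts tin on the carbon α to the ester and H cis to it, so the pentyl chain ends cis to the ester, the geometry needed for the Z target.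

**Step 9**
Reactants: 17 2-(trimethylsilyl)ethyl (2E)-2-(tributylstannyl)oct-2-enoate
Product: 18 2-(trimethylsilyl)ethyl (2E)-2-iodooct-2-enoate
Conditions: I2 (1.05 equiv), CH2Cl2, 0 °C; aq. Na2S2O3, aq. KF
Reagents that add atoms: iodine, II
Why: Iododestannylation (electrophilic ipso substitution at C–Sn) proceeds with retention of alkene geometry.

**Step 10**
Reactants: 10 [(2S)-2-(prop-1-en-2-yl)-2,3-dihydro-1-benzofuran-5-yl]methyl (2RS)-2-chloropropanoate; 18 2-(trimethylsilyl)ethyl (2E)-2-iodooct-2-enoate
Product: 19 4-{[(2S)-2-(prop-1-en-2-yl)-2,3-dihydro-1-benzofuran-5-yl]methyl} 1-[2-(trimethylsilyl)ethyl] (2Z,3R)-2-hexylidene-3-methylbutanedioate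
Conditions: NiBr2·diglyme (10 mol%), (4S,4'S)-4,4'-diheptyl-4,4',5,5'-tetrahydro-2,2'-bioxazole (12 mol%), Mn powder (3 equiv), Me3SiCl (10 mol%), DMA, 5 °C; 18 used at 1.5 equiv
Reagents that add atoms: none
Why: Proposed new method: a nickel-catalysed enantioconvergent reductive cross-electrophile coupling in which the C(sp2) partner is an α-iodo-α,β-unsaturated ester, a substrate class not yet shown for this reactivity; zerovalent nickel carrying the chiral bioxazoline adds to the C–I bond of 18 with retention to give a C-bound divalent alkenylnickel iodide, monovalent nickel abstracts chlorine from either epimer of 10 to give one planar α-ester radical (the source of stereoconvergence), the radical is captured to a trivalent alkyl(alkenyl)nickel, and reductive elimination in the chiral pocket forms the C2–C3 bond and sets 3R under catalyst control (the 2S centre is remote), while Mn returns nickel to the zerovalent state; the electrophilic α-ester radical is polarity-mismatched for Giese addition to the electron-poor iodoenoate, and the non-basic medium leaves the acidic C3–H and the Z alkene unequilibrated; the closest known reaction type is the nickel/bis(oxazoline)-catalysed asymmetric reductive coupling of racemic α-chloro esters with aryl iodides and of benzylic chlorides with alkenyl bromides.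

**Step 11**
Reactants: 19 4-{[(2S)-2-(prop-1-en-2-yl)-2,3-dihydro-1-benzofuran-5-yl]methyl} 1-[2-(trimethylsilyl)ethyl] (2Z,3R)-2-hexylidene-3-methylbutanedioate
Product: 21 (2Z,3R)-2-hexylidene-3-methyl-4-oxo-4-{[(2S)-2-(prop-1-en-2-yl)-2,3-dihydro-1-benzofuran-5-yl]methoxy}butanoic acid, via carboxylate salt 20 (not isolated)
Conditions: tris(dimethylamino)sulfonium difluorotrimethylsilicate, [(Me2N)3S][Me3SiF2] (TASF, 1.5 equiv), DMF, 0 °C; then cold 0.1 M HCl to pH 3–4
Reagents that add atoms: none
Why: Fluoride attacks silicon and triggers β-elimination of the 2-silylethyl ester to ethene, Me3SiF and the carboxylate under aprotic, weakly basic conditions that should leave the benzylic ester, the C3 centre and the Z alkene intact; cold dilute acid then frees the acid.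

**Compound list**
1 | 4-bromophenol | Oc1ccc(Br)cc1 | starting material
2 | 4-bromo-2-iodophenol | Oc1ccc(Br)cc1I | intermediate
3 | isoprene | C=CC(C)=C | starting material
4 | (2S)-5-bromo-2-(prop-1-en-2-yl)-2,3-dihydro-1-benzofuran | C=C(C)[C@@H]1Cc2cc(Br)ccc2O1 | intermediate
5 | aryllithium from 4 (not isolated) | C=C(C)[C@@H]1Cc2cc([Li])ccc2O1 | intermediate
6 | lithium hemiaminalate from 5 and DMF (not isolated) | C=C(C)[C@@H]1Cc2cc(C(O[Li])N(C)C)ccc2O1 | intermediate
7 | (2S)-2-(prop-1-en-2-yl)-2,3-dihydro-1-benzofuran-5-carbaldehyde | C=C(C)[C@@H]1Cc2cc(C=O)ccc2O1 | intermediate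
8 | [(2S)-2-(prop-1-en-2-yl)-2,3-dihydro-1-benzofuran-5-yl]methanol | C=C(C)[C@@H]1Cc2cc(CO)ccc2O1 | intermediate
9 | 2-chloropropanoyl chloride (racemic) | CC(Cl)C(=O)Cl | starting material
10 | [(2S)-2-(prop-1-en-2-yl)-2,3-dihydro-1-benzofuran-5-yl]methyl (2RS)-2-chloropropanoate | C=C(C)[C@@H]1Cc2cc(COC(=O)C(C)Cl)ccc2O1 | intermediate
11 | hept-1-yne | CCCCCC#C | starting material
12 | lithium heptynide (not isolated) | CCCCCC#C[Li] | intermediate
13 | lithium oct-2-ynoate (not isolated) | CCCCCC#CC(=O)O[Li] | intermediate
14 | oct-2-ynoic acid | CCCCCC#CC(=O)O | intermediate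
15 | O-acylisourea of 14 with DCC (not isolated) | CCCCCC#CC(=O)OC(=NC1CCCCC1)NC1CCCCC1 | intermediate
16 | 2-(trimethylsilyl)ethyl oct-2-ynoate | CCCCCC#CC(=O)OCC[Si](C)(C)C | intermediate
17 | 2-(trimethylsilyl)ethyl (2E)-2-(tributylstannyl)oct-2-enoate | CCCCC/C=C(/[Sn](CCCC)(CCCC)CCCC)C(=O)OCC[Si](C)(C)C | intermediate
18 | 2-(trimethylsilyl)ethyl (2E)-2-iodooct-2-enoate | CCCCC/C=C(/I)C(=O)OCC[Si](C)(C)C | intermediate
19 | 4-{[(2S)-2-(prop-1-en-2-yl)-2,3-dihydro-1-benzofuran-5-yl]methyl} 1-[2-(trimethylsilyl)ethyl] (2Z,3R)-2-hexylidene-3-methylbutanedioate | C=C(C)[C@@H]1Cc2cc(COC(=O)[C@H](C)/C(=C/CCCCC)C(=O)OCC[Si](C)(C)C)ccc2O1 | intermediate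
20 | tris(dimethylamino)sulfonium carboxylate of 21 (not isolated) | C=C(C)[C@@H]1Cc2cc(COC(=O)[C@H](C)/C(=C/CCCCC)C(=O)[O-])ccc2O1.CN(C)[S+](N(C)C)N(C)C | intermediate
21 | (2Z,3R)-2-hexylidene-3-methyl-4-oxo-4-{[(2S)-2-(prop-1-en-2-yl)-2,3-dihydro-1-benzofuran-5-yl]methoxy}butanoic acid | C=C(C)[C@@H]1Cc2cc(COC(=O)[C@H](C)/C(=C/CCCCC)C(=O)O)ccc2O1 | target

**Step count**
Total steps: 11. Longest linear sequence: 7 (steps 1, 2, 3, 4, 5, 10, 11); the other branch is steps 6 to 9.

**Three steps most likely to fail**

Step 10 (the proposed nickel coupling). The risks are loss of alkene geometry at the alkenylnickel stage, addition of the α-ester radical to the isopropenyl group, opening of the allylic aryl ether by zerovalent nickel, and low selectivity with a primary benzylic ester. The fallback uses known chemistry, sets out from 8 and 18, and comes back at 19. Alcohol 8 is acylated with 2-bromopropanoyl bromide and pyridine to [(2S)-2-(prop-1-en-2-yl)-2,3-dihydro-1-benzofuran-5-yl]methyl (2RS)-2-bromopropanoate F1. Zinc dust (activated with Me3SiCl, THF) inserts to give the bromozinc Reformatsky reagent F2, which is not isolated and is coupled with 18 under Pd(PPh3)4 catalysis, a Negishi-type coupling of a Reformatsky reagent with an alkenyl iodide that keeps the alkene geometry. This coupling is not selective at C3 and gives 19 together with its (2Z,3S)-epimer F3; the two diastereomers are separated by preparative HPLC on a chiral stationary phase, and 19 goes on to step 11.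

Step 2. The risks are competing insertion into C–Br, lower selectivity with an aryl iodide than with the bromides this ligand class is normally used with, and the regiochemistry with isoprene. The fallback sets out from 1 and comes back at 4.
- 4-Bromophenol 1 is C-prenylated at the ortho position (NaH, 1-bromo-3-methylbut-2-ene, toluene) to 4-bromo-2-(3-methylbut-2-en-1-yl)phenol F4.
- F4 is silylated (triisopropylsilyl chloride, imidazole, DMF) to [4-bromo-2-(3-methylbut-2-en-1-yl)phenoxy]tri(propan-2-yl)silane F5.
- Shi epoxidation with the D-fructose-derived ketone (1,2:4,5-di-O-isopropylidene-β-D-erythro-2,3-hexodiulo-2,6-pyranose), Oxone (2KHSO5·KHSO4·K2SO4) and K2CO3 in MeCN/dimethoxymethane/buffer at 0 °C gives (3R)-3-({5-bromo-2-[tri(propan-2-yl)silyloxy]phenyl}methyl)-2,2-dimethyloxirane F6.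
- Tetrabutylammonium fluoride in THF frees the phenoxide, which opens the epoxide 5-exo at the secondary carbon with inversion to 2-[(2S)-5-bromo-2,3-dihydro-1-benzofuran-2-yl]propan-2-ol F7.
- Dehydration with Burgess reagent (methyl N-(triethylammoniosulfonyl)carbamate, toluene, 50 °C) gives 4.

Step 11. The risk is that fluoride acts as a base on 19 and epimerises C3 or moves the double bond into the tetrasubstituted position. The fallback sets out from 18 and comes back at 21. The silylethyl group is removed from 18 with TASF (DMF, 0 °C, then dilute HCl), before any stereocentre exists, to give (2E)-2-iodooct-2-enoic acid F8. tert-Butyldimethylsilyl chloride and imidazole convert it into tert-butyldimethylsilyl (2E)-2-iodooct-2-enoate F9, used crude. The step 10 coupling of F9 with 10 gives the tert-butyldimethylsilyl ester of 21, F10, and AcOH/THF/H2O at rt hydrolyses this silyl ester to 21 without fluoride or base.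

**Further compounds**
F1 | step 10 | [(2S)-2-(prop-1-en-2-yl)-2,3-dihydro-1-benzofuran-5-yl]methyl (2RS)-2-bromopropanoate | C=C(C)[C@@H]1Cc2cc(COC(=O)C(C)Br)ccc2O1
F2 | step 10 | bromozinc Reformatsky reagent of F1 | C=C(C)[C@@H]1Cc2cc(COC(=O)C(C)[Zn]Br)ccc2O1
F3 | step 10 | 4-{[(2S)-2-(prop-1-en-2-yl)-2,3-dihydro-1-benzofuran-5-yl]methyl} 1-[2-(trimethylsilyl)ethyl] (2Z,3S)-2-hexylidene-3-methylbutanedioate | C=C(C)[C@@H]1Cc2cc(COC(=O)[C@@H](C)/C(=C/CCCCC)C(=O)OCC[Si](C)(C)C)ccc2O1
F4 | step 2 | 4-bromo-2-(3-methylbut-2-en-1-yl)phenol | CC(C)=CCc1cc(Br)ccc1O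
F5 | step 2 | [4-bromo-2-(3-methylbut-2-en-1-yl)phenoxy]tri(propan-2-yl)silane | CC(C)=CCc1cc(Br)ccc1O[Si](C(C)C)(C(C)C)C(C)C
F6 | step 2 | (3R)-3-({5-bromo-2-[tri(propan-2-yl)silyloxy]phenyl}methyl)-2,2-dimethyloxirane | CC1(C)O[C@@H]1Cc1cc(Br)ccc1O[Si](C(C)C)(C(C)C)C(C)C
F7 | step 2 | 2-[(2S)-5-bromo-2,3-dihydro-1-benzofuran-2-yl]propan-2-ol | CC(C)(O)[C@@H]1Cc2cc(Br)ccc2O1
F8 | step 11 | (2E)-2-iodooct-2-enoic acid | CCCCC/C=C(/I)C(=O)O
F9 | step 11 | tert-butyldimethylsilyl (2E)-2-iodooct-2-enoate | CCCCC/C=C(/I)C(=O)O[Si](C)(C)C(C)(C)C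
F10 | step 11 | 1-(tert-butyldimethylsilyl) 4-{[(2S)-2-(prop-1-en-2-yl)-2,3-dihydro-1-benzofuran-5-yl]methyl} (2Z,3R)-2-hexylidene-3-methylbutanedioate | C=C(C)[C@@H]1Cc2cc(COC(=O)[C@H](C)/C(=C/CCCCC)C(=O)O[Si](C)(C)C(C)(C)C)ccc2O1
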